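**Retrosynthetic overview**

- Numbering follows isochroman-1-one (C1 lactone carbonyl, O2, C3, C4, C4a, C5 to C8, C8a). Ring A is the carbocycle and is bought. Ring B is the lactone, the only ring made, and it is made last.
- Final disconnection C8a–C1: a hydrogen oxalate on the C3 oxygen loses CO2 to give an alkoxycarbonyl radical. This radical attacks ring A at the 1,4-benzoquinone oxidation level and closes ring B. Re-aromatisation then gives the free 5,8-hydroquinone, which is the target itself.
- Enabling feature: the two para oxygen atoms on C5 and C8 of ring A let ring A be a quinone. In that quinone C8a is an unsubstituted enone carbon (β to C5=O across C4a=C8a, α to C8=O) next to the C4–C3–O2 tether, so C8a–H is functionalised without halogen, aryl–metal bond or phenol protection.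
- The quinone comes from a 2,5-dimethoxyphenyl group by oxidative demethylation. C4–C4a comes from opening an (R)-oxirane with 2,5-dimethoxyphenylmagnesium bromide. C3 is set by hydrolytic kinetic resolution.
- The side-chain carbinol centre comes from (S)-propylene oxide and but-3-enylmagnesium bromide. The succinate goes on early as its tert-butyl ester and is unmasked together with the oxalate.

Key step: step 10

Assumption: the hydrolytic kinetic resolution is taken to follow its usual sense for unbranched alkyl oxiranes, so the (R,R)-catalyst leaves the (R)-oxirane.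

**Step 1**
Reactants: 1 (S)-propylene oxide; 2 but-3-enylmagnesium bromide
Product: 3 (2S)-hept-6-en-2-ol
Conditions: CuI (10 mol %), THF, −40 to −20 °C; then aq NH4Cl
Reagents that add atoms: none
Why: Copper-catalysed SN2 opening of a terminal epoxide by a Grignard reagent occurs at the unsubstituted carbon, so the C–O stereocentre of 1 passes unchanged into 3 as (S).

**Step 2**
Reactants: 3 (2S)-hept-6-en-2-ol; 4 4-tert-butoxy-4-oxobutanoic acid (mono-tert-butyl succinate)
Product: 5 tert-butyl (2S)-hept-6-en-2-yl butanedioate
Conditions: DCC, DMAP (10 mol %), CH2Cl2, 0 °C to rt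
Reagents that add atoms: none
Why: Steglich esterification acylates the alcohol oxygen without touching the C–O bond, so (S) is retained, and the tert-butyl ester masks the later free acid.

**Step 3**
Reactants: 5 tert-butyl (2S)-hept-6-en-2-yl butanedioate
Product: 6 tert-butyl (2S)-5-(oxiran-2-yl)pentan-2-yl butanedioate (both oxirane epimers)
Conditions: mCPBA, CH2Cl2, 0 °C to rt
Reagents that add atoms: mCPBA (3-chloroperoxybenzoic acid), OOC(=O)c1cccc(Cl)c1
Why: Prilezhaev epoxidation of the only alkene leaves the esters alone, and since the remote centre gives no facial control, both epimers are expected and step 4 sorts them.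

**Step 4**
Reactants: 6 tert-butyl (2S)-5-(oxiran-2-yl)pentan-2-yl butanedioate (both oxirane epimers)
Product: 7 tert-butyl (2S)-5-[(2R)-oxiran-2-yl]pentan-2-yl butanedioate
Conditions: (R,R)-(salen)Co(OAc) [salen = N,N'-bis(3,5-di-tert-butylsalicylidene)cyclohexane-1,2-diamine dianion] (0.5 mol %), H2O (0.55 equiv), THF, 0 °C to rt; chromatography
Reagents that add atoms: none
Why: In the hydrolytic kinetic resolution the chiral cobalt catalyst hydrolyses the (S)-oxirane epimer to a polar diol and leaves the (R)-oxirane, which sets the future C3 under pure catalyst control.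

**Step 5**
Reactants: 7 tert-butyl (2S)-5-[(2R)-oxiran-2-yl]pentan-2-yl butanedioate; 8 2,5-dimethoxyphenylmagnesium bromide
Product: 9 tert-butyl (2S,6R)-7-(2,5-dimethoxyphenyl)-6-hydroxyheptan-2-yl butanedioate
Conditions: CuI (10 mol %), THF, −40 to −20 °C; then aq NH4Cl
Reagents that add atoms: none
Why: Copper-catalysed SN2 opening at the oxirane CH2 forms C4–C4a and leaves the C3–O bond and its (R) configuration untouched, and at low temperature it should outrun addition to the two hindered esters.

**Step 6**
Reactants: 10 oxalyl chloride; 11 tert-butanol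
Product: 12 tert-butyl 2-chloro-2-oxoacetate
Conditions: Et2O, 0 °C to rt; volatiles removed, used crude
Reagents that add atoms: none
Why: This is nucleophilic acyl substitution (mono-alcoholysis of a diacid chloride), and the bulky alcohol with the less electrophilic mono-ester chloride should stop it after one exchange.

**Step 7**
Reactants: 9 tert-butyl (2S,6R)-7-(2,5-dimethoxyphenyl)-6-hydroxyheptan-2-yl butanedioate; 12 tert-butyl 2-chloro-2-oxoacetate
Product: 13 tert-butyl (2S,6R)-6-[(tert-butoxy)(oxo)acetoxy]-7-(2,5-dimethoxyphenyl)heptan-2-yl butanedioate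
Conditions: pyridine (2 equiv), CH2Cl2, 0 °C
Reagents that add atoms: none
Why: O-acylation of the secondary alcohol by a very reactive acid chloride (nucleophilic acyl substitution) places the future C1 on O2 with retention at C3.

**Step 8**
Reactants: 13 tert-butyl (2S,6R)-6-[(tert-butoxy)(oxo)acetoxy]-7-(2,5-dimethoxyphenyl)heptan-2-yl butanedioate
Product: 14 tert-butyl (2S,6R)-6-[(tert-butoxy)(oxo)acetoxy]-7-(3,6-dioxocyclohexa-1,4-dien-1-yl)heptan-2-yl butanedioate
Conditions: (NH4)2Ce(NO3)6 (2.5 equiv), MeCN/H2O 2:1, 0 °C, short contact time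
Reagents that add atoms: water, O
Why: In the oxidative demethylation of a hydroquinone dimethyl ether by tetravalent cerium, two one-electron oxidations and ipso attack of water expel methanol, and the esters and stereocentres should tolerate the cold, brief, acidic conditions.

**Step 9**
Reactants: 14 tert-butyl (2S,6R)-6-[(tert-butoxy)(oxo)acetoxy]-7-(3,6-dioxocyclohexa-1,4-dien-1-yl)heptan-2-yl butanedioate
Product: 15 4-{[(2S,6R)-6-(carboxycarbonyloxy)-7-(3,6-dioxocyclohexa-1,4-dien-1-yl)heptan-2-yl]oxy}-4-oxobutanoic acid
Conditions: CF3CO2H/CH2Cl2 1:2, 0 °C to rt; evaporation with toluene, used at once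
Reagents that add atoms: none
Why: Acidolysis of both tert-butyl esters (E1 loss of the tert-butyl cation) is done at the quinone stage because the electron-poor ring cannot be tert-butylated and the secondary alkyl esters are inert to anhydrous acid.

**Step 10**
Reactants: 15 4-{[(2S,6R)-6-(carboxycarbonyloxy)-7-(3,6-dioxocyclohexa-1,4-dien-1-yl)heptan-2-yl]oxy}-4-oxobutanoic acid
Product: 18 aspergimarin B, via alkoxycarbonyl radical 16 (not isolated), via cyclised keto tautomer 17 (not isolated)
Conditions: [Ir(dF(CF3)ppy)2(dtbbpy)]PF6 (2 mol %), 2,6-lutidine (1.0 equiv), degassed MeCN (5 mM), 450 nm LED, Ar, 25 °C; then dilute aq HCl wash under Ar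
Reagents that add atoms: none
Why: Proposed new method: under blue light the iridium photocatalyst shuttles one electron from the oxalate carboxylate of 15 to the quinone pool (the excited catalyst is quenched by quinone and the tetravalent iridium so formed oxidises the carboxylate), CO2 leaves, the σ-type alkoxycarbonyl radical 16 adds to C8a, and the resulting C4a radical (α to C5=O) takes the parked electron and a proton back to give 17, which enolises to the aromatic hydroquinone 18, so the step is redox-neutral. The closest known reaction types are the photoredox decarboxylation of alkyl oxalate salts followed by Giese-type addition or lactone-forming cyclisation of the alkoxycarbonyl radical, the Minisci alkoxycarbonylation by oxalic acid monoesters, and the decarboxylative radical C–H alkylation and acylation of quinones; new is their union in an intramolecular attack on a benzoquinone. Ring B, the only ring closed, forms by 6-endo-trig attack on C4a=C8a, while the 5-exo mode would have to hit the fully substituted C4a and would give a spiro radical that cannot aromatise. No lasting stereocentre is created (C8a of 17 is flattened by enolisation), and C3 and the side-chain centre keep their configuration because no bond to them is broken and a secondary alkoxycarbonyl radical loses its second CO2 only slowly. Site selectivity (C8a and not C6 or C7, which intermolecular radicals prefer) is secured by the short C4–C3–O2 tether together with high dilution. Chemoselectivity between the two carboxyl groups is secured by acidity, since one equivalent of 2,6-lutidine ionises only the much more acidic hydrogen oxalate and only a carboxylate is oxidised, and the product survives because its acyl group makes it the poorest reductant present.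

**Compound list**

1 | (S)-propylene oxide, (2S)-2-methyloxirane | C[C@H]1CO1 | starting material
2 | but-3-enylmagnesium bromide | C=CCC[Mg]Br | starting material
3 | (2S)-hept-6-en-2-ol | C[C@@H](CCCC=C)O | intermediate
4 | 4-tert-butoxy-4-oxobutanoic acid | OC(=O)CCC(=O)OC(C)(C)C | starting material
5 | tert-butyl (2S)-hept-6-en-2-yl butanedioate | C[C@@H](CCCC=C)OC(=O)CCC(=O)OC(C)(C)C | intermediate
6 | tert-butyl (2S)-5-(oxiran-2-yl)pentan-2-yl butanedioate, both oxirane epimers | C[C@@H](CCCC1CO1)OC(=O)CCC(=O)OC(C)(C)C | intermediate
7 | tert-butyl (2S)-5-[(2R)-oxiran-2-yl]pentan-2-yl butanedioate | C[C@@H](CCC[C@@H]1CO1)OC(=O)CCC(=O)OC(C)(C)C | intermediate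
8 | 2,5-dimethoxyphenylmagnesium bromide | COc1ccc(OC)c([Mg]Br)c1 | starting material
9 | tert-butyl (2S,6R)-7-(2,5-dimethoxyphenyl)-6-hydroxyheptan-2-yl butanedioate | C[C@@H](CCC[C@@H](O)Cc1cc(OC)ccc1OC)OC(=O)CCC(=O)OC(C)(C)C | intermediate
10 | oxalyl chloride | ClC(=O)C(=O)Cl | starting material
11 | tert-butanol | CC(C)(C)O | starting material
12 | tert-butyl 2-chloro-2-oxoacetate | CC(C)(C)OC(=O)C(=O)Cl | intermediate
13 | tert-butyl (2S,6R)-6-[(tert-butoxy)(oxo)acetoxy]-7-(2,5-dimethoxyphenyl)heptan-2-yl butanedioate | C[C@@H](CCC[C@@H](OC(=O)C(=O)OC(C)(C)C)Cc1cc(OC)ccc1OC)OC(=O)CCC(=O)OC(C)(C)C | intermediate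
14 | tert-butyl (2S,6R)-6-[(tert-butoxy)(oxo)acetoxy]-7-(3,6-dioxocyclohexa-1,4-dien-1-yl)heptan-2-yl butanedioate | C[C@@H](CCC[C@@H](OC(=O)C(=O)OC(C)(C)C)CC1=CC(=O)C=CC1=O)OC(=O)CCC(=O)OC(C)(C)C | intermediate
15 | 4-{[(2S,6R)-6-(carboxycarbonyloxy)-7-(3,6-dioxocyclohexa-1,4-dien-1-yl)heptan-2-yl]oxy}-4-oxobutanoic acid | C[C@@H](CCC[C@@H](OC(=O)C(=O)O)CC1=CC(=O)C=CC1=O)OC(=O)CCC(=O)O | intermediate
16 | alkoxycarbonyl radical on the C3 oxygen (15 minus CO2 and H) | C[C@@H](CCC[C@@H](O[C]=O)CC1=CC(=O)C=CC1=O)OC(=O)CCC(=O)O | intermediate
17 | cyclised keto tautomer (5-hydroxy-8-oxo-8,8a-dihydro form of the target, C8a unassigned) | C[C@@H](CCC[C@@H]1CC2=C(O)C=CC(=O)C2C(=O)O1)OC(=O)CCC(=O)O | intermediate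
18 | aspergimarin B, 4-{[(2S)-5-[(3R)-5,8-dihydroxy-1-oxo-3,4-dihydro-1H-isochromen-3-yl]pentan-2-yl]oxy}-4-oxobutanoic acid | C[C@@H](CCC[C@@H]1Cc2c(O)ccc(O)c2C(=O)O1)OC(=O)CCC(=O)O | target

**Step count and risks**

Total step count: 10. Longest linear sequence: 9 (steps 1 to 5 and 7 to 10).

Steps most likely to fail:

**Step 10.**
- What may go wrong: the excited quinone may abstract hydrogen from its own side chain. The 6-endo closure may be slow enough for the radical to abstract hydrogen or lose its second CO2. The succinate carboxyl may also be oxidised late in the run.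
- Fallback: known chemistry, a palladium-catalysed carbonylative lactonisation of an aryl bromide, setting out from 7.
- 2-Bromo-1,4-dimethoxybenzene is magnesiated between Br and OMe with TMPMgCl·LiCl (THF, −20 °C) to the arylmagnesium chloride F1.
- F1 opens 7 under CuI catalysis to the bromo alcohol F2.
- CO (1 atm), Pd(OAc)2, 1,1'-bis(diphenylphosphino)ferrocene and Et3N in toluene at 100 °C should turn F2 into the 5,8-dimethoxy lactone F3. C8a–C1 forms by CO insertion into the aryl–palladium bond, and the C3 oxygen captures the acyl group.
- BBr3 (CH2Cl2, −78 to 0 °C) should then remove both methyl ethers and the tert-butyl ester. The fallback comes back to the route at 18.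

**Step 5.**
- What may go wrong: the aryl Grignard reagent may add to an ester carbonyl, or magnesium halide may open the oxirane to a halohydrin.
- Fallback: replace the carbanionic reagent by a nickel-catalysed reductive cross-electrophile coupling, setting out from 7.
- 7 and 2-iodo-1,4-dimethoxybenzene are coupled with NiCl2(dme), 2,2'-bipyridine, NaI, Et3N·HCl and Mn powder in DMPU at rt.
- Iodide opens the oxirane at its CH2 end, and the iodohydrin is joined to the aryl–nickel species. The C3–O bond stays untouched.
- It comes back to the route at 9 and makes no new compound (F0).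

**Step 8.**
- What may go wrong: the activated mixed oxalate may be lost by hydrolysis in the acidic aqueous medium, or the arene radical cation may couple oxidatively.
- Fallback: unmask the quinone reductively and then by a mild neutral oxidation, setting out from 7.
- 1,4-Bis(benzyloxy)-2-bromobenzene and Mg give the aryl Grignard reagent F4.
- F4 opens 7 (CuI, THF, −40 °C) to the bis(benzyl ether) alcohol F5.
- Acylation with 12 and pyridine gives the bis(benzyl ether) mixed oxalate F6.
- H2 over palladium on carbon in EtOAc gives the hydroquinone F7, which is oxidised at once with Ag2O and MgSO4 in Et2O. The fallback comes back to the route at 14.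

**Further compounds**

F1 | step 10 | (2-bromo-3,6-dimethoxyphenyl)magnesium chloride | COc1ccc(OC)c([Mg]Cl)c1Br
F2 | step 10 | tert-butyl (2S,6R)-7-(2-bromo-3,6-dimethoxyphenyl)-6-hydroxyheptan-2-yl butanedioate | C[C@@H](CCC[C@@H](O)Cc1c(OC)ccc(OC)c1Br)OC(=O)CCC(=O)OC(C)(C)C
F3 | step 10 | tert-butyl (2S)-5-[(3R)-5,8-dimethoxy-1-oxo-3,4-dihydro-1H-isochromen-3-yl]pentan-2-yl butanedioate | C[C@@H](CCC[C@@H]1Cc2c(OC)ccc(OC)c2C(=O)O1)OC(=O)CCC(=O)OC(C)(C)C
F0 | step 5 | none | none
F4 | step 8 | [2,5-bis(benzyloxy)phenyl]magnesium bromide | Br[Mg]c1cc(OCc2ccccc2)ccc1OCc1ccccc1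
F5 | step 8 | tert-butyl (2S,6R)-7-[2,5-bis(benzyloxy)phenyl]-6-hydroxyheptan-2-yl butanedioate | C[C@@H](CCC[C@@H](O)Cc1cc(OCc2ccccc2)ccc1OCc1ccccc1)OC(=O)CCC(=O)OC(C)(C)C
F6 | step 8 | tert-butyl (2S,6R)-7-[2,5-bis(benzyloxy)phenyl]-6-[(tert-butoxy)(oxo)acetoxy]heptan-2-yl butanedioate | C[C@@H](CCC[C@@H](OC(=O)C(=O)OC(C)(C)C)Cc1cc(OCc2ccccc2)ccc1OCc1ccccc1)OC(=O)CCC(=O)OC(C)(C)C
F7 | step 8 | tert-butyl (2S,6R)-6-[(tert-butoxy)(oxo)acetoxy]-7-(2,5-dihydroxyphenyl)heptan-2-yl butanedioate | C[C@@H](CCC[C@@H](OC(=O)C(=O)OC(C)(C)C)Cc1cc(O)ccc1O)OC(=O)CCC(=O)OC(C)(C)C
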